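The constants used here are invented; the result is computed.

Litres per mole per second, multiplied by a concentration, give a rate per second, and that was the arithmetic I used on these set-ups.

| setting | Wednesday's | Saturday's | Monday's | Friday's |
|---|---|---|---|---|
| starting material | 0.20 mM (fed, over 6.40 s) | 0.20 mM | 0.20 mM | 0.20 mM |
| reagent | 0.220 mM | 0.220 mM | 0.220 mM | 0.220 mM |
| second substrate | 0.100 mM | 0.100 mM | 0.100 mM | 0.100 mM (fed, over 6.40 s) |
| time | 8.0 s |  | 8.0 s | 8.0 s |
| remark | all but starting material at the start; starting material goes in evenly over 6.40 s, the run ends at 8.0 s | one stirred flow tank at steady state, fed with the mixture as stated, mean residence time 8.0 s | everything together in a closed stirred flask, run for 8.0 s | all but second substrate at the start; second substrate goes in evenly over 6.40 s, the run ends at 8.0 s |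

    starting material + reagent → target (k1 = 2040 L mol⁻¹ s⁻¹)
    second substrate + reagent → second product (k2 = 559 L mol⁻¹ s⁻¹)
    starting material + second substrate → cross product (k3 = 12300 L mol⁻¹ s⁻¹)
    target ⇌ isomer of the product (K4 = 4.78, k4 = 0.0233 s⁻¹)
    reagent + target → over-reaction product (k5 = 194 L mol⁻¹ s⁻¹)

1. the set-up with the highest amount of target at the outlet or at the end, in percent of the starting material put in ("none" if the first two lie within 2 percentage points) (Wednesday's / Saturday's / Monday's / Friday's / none)
2. amount of target at the outlet or at the end, in percent of the starting material put in, Wednesday's
3. amount of target at the outlet or at the end, in percent of the starting material put in, Saturday's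
4. amount of target at the outlet or at the end, in percent of the starting material put in, Monday's
5. amount of target at the outlet or at the end, in percent of the starting material put in, Friday's

- the stated concentrations are those of everything mixed, before any reaction; amounts are the same in each set-up
- the feed brings no volume worth counting
- run time (Wednesday's): 8.0 s

Starting material had two exits: towards target at 0.449 s⁻¹ and towards cross product at 1.23 s⁻¹, both pseudo-first-order at the charged concentrations, and the cross exit was faster than the target exit. Their rate constants stood in a selectivity factor of 6.03. At the charge, the target exit took 26.7% of the flow; I carried this as the split, the rate towards target divided by the sum of the rates through both exits at a given moment.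

A second way to Monday's flask was to count the charge. The cross step consumes one of each partner, and [second substrate] was half of [starting material], so the cross product could claim that half and leave 50.0% of the starting material for other routes. The two ways parted, and each cheated. The split at the charge froze [second substrate], whereas on Monday's that substrate had a half-life of 0.282 s against starting material at its charged concentration, shorter than the 1.5 s of starting material by the target step. The count sent the whole remainder to target, though the scheme lets target pass on to isomer of the product and over-reaction product. I therefore placed Monday's between 26.7% and 50.0%.

The split contains no [starting material], and on Wednesday's [reagent] and [second substrate] began as charged, so that flask started at the same 26.7%. On Friday's, second substrate came in at 0.0156 mM s⁻¹ and at the start lived 0.387 s, much less than the 6.40 s of the feed. So, once the feed had run for about that lifetime, and with [starting material] and [reagent] still taken as charged, I reckoned [second substrate] near 0.00605 mM and the split at 85.8%, higher than Wednesday's starting split. I put Friday's first.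

The forecast differed from me and put Wednesday's first, on the ground that “dosing the starting material lets the reagent and side reaction use up much of the second substrate while little starting material is present”.

The simulation gave Friday's as the best set-up.

| Set-up | Forecast | Simulation |
|---|---|---|
| Wednesday's | 46% | 36.6% |
| Saturday's | 31% | 30.5% |
| Monday's | 36% | 37.4% |
| Friday's | 41% | 50.4% |

On Monday's, the half-life of starting material by the cross step, 0.56 s, was shorter than its 1.5 s by the target step, which is the comparison inside the split of 26.7% at the charge, and target stood at 37.4% at the end of the run. Friday's, with its reckoned early split of 85.8%, ended 13 percentage points higher than Monday's, at 50.4%.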